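The benzene ring is built, not bought. Its substitution pattern (C1 carrying the fully substituted carbinol carbon, C2–OH ortho to it, C4–CH2O para to it) maps onto the two carbons of an alkynylboronate (C1, C2) and C3–C6 of methyl coumalate, whose 5-ester becomes the CH2O carbon. One thermal Diels–Alder/CO2-extrusion closes the ring with both new C–C bonds and sets boron (latent phenol), ester and a prochiral oxetane (latent triol) in place. The precursor is the pinacol alkynylboronate of TES-protected 3-ethynyloxetan-3-ol. Ester reduction and acylation, catalytic bromide desymmetrisation of the oxetane, opening of the derived epoxy alcohol by angelic acid and a neutral C–B oxidation finish the route.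

Key step: step 3

Remark: the squaramide antipode that leads to the 2R centre is assumed to be assigned on a model oxetane, and (R)-2-methylbutanoic acid is taken as bought in enantiopure form.

Step 1
Reactants: 1 3-ethynyloxetan-3-ol
Product: 2 triethyl[(3-ethynyloxetan-3-yl)oxy]silane
Conditions: Et3SiCl, imidazole, DMAP (cat.), DMF, 0 °C → rt
Reagents that add atoms: chlorotriethylsilane, CC[Si](Cl)(CC)CC
Why: Silyl ether formation on a tertiary propargylic alcohol that the small alkyne and the tied-back oxetane leave accessible; the triethylsilyl group is chosen because it should survive the organolithium, the 160 °C cycloaddition, the hydride and the silyl bromide, yet leave with fluoride exactly when the tertiary alkoxide is needed in step 6.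

Step 2
Reactants: 2 triethyl[(3-ethynyloxetan-3-yl)oxy]silane
Product: 5 2-{[3-(triethylsilyloxy)oxetan-3-yl]ethynyl}-4,4,5,5-tetramethyl-1,3,2-dioxaborolane, via lithium acetylide 3 (not isolated), via lithium alkynylborate 4 (not isolated)
Conditions: n-BuLi, THF, −78 °C; iPrOBpin, −78 °C; HCl in Et2O (1.0 equiv), −78 °C → rt; filtered, used crude
Reagents that add atoms: 2-isopropoxy-4,4,5,5-tetramethyl-1,3,2-dioxaborolane, CC(C)OB1OC(C)(C)C(C)(C)O1
Why: Standard alkynylboronate synthesis by alkyne deprotonation, borylation to the ate complex and collapse with exactly one equivalent of anhydrous acid, which the ate complex should consume at −78 °C before it can touch the silyl ether or the oxetane; the moisture-sensitive product is not chromatographed.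

Step 3
Reactants: 5 2-{[3-(triethylsilyloxy)oxetan-3-yl]ethynyl}-4,4,5,5-tetramethyl-1,3,2-dioxaborolane, 6 methyl coumalate
Product: 8 methyl 3-(4,4,5,5-tetramethyl-1,3,2-dioxaborolan-2-yl)-4-[3-(triethylsilyloxy)oxetan-3-yl]benzoate, via bicyclic lactone adduct 7 (not isolated)
Conditions: 6 (excess), mesitylene, 160 °C, sealed tube
Reagents that add atoms: none
Why: The alkyne adds thermally across C3 and C6 of the electron-poor 2-pyrone diene in a concerted [4+2] cycloaddition to give the 2-oxabicyclo[2.2.2]octadienone 7, which ejects CO2 in a retro-[4+2] step and is thereby aromatic without any oxidant. The closest known reaction type is the Diels–Alder/retro-Diels–Alder benzannulation of 2-pyrones with alkynylboronic esters to arylboronic esters. The benzene ring is closed by intermolecular cycloaddition, which forms the bonds pyrone C3–C(oxetanyl) and pyrone C6–C(boron), followed by cycloreversion; no stereocentre is created, since the two bridgehead centres of 7 are lost on aromatisation. The step needs regiocontrol: C6 of the coumalate (β to the ester, vinylogous to the lactone carbonyl) carries the largest LUMO coefficient and should bond to the boron-bearing alkyne carbon, which plays the part of the unsubstituted carbon of a terminal alkyne, and terminal alkynes are known to give 4-substituted benzoates with coumalates. This orientation is untested for this pair and is the single open point of the route; the silyl ether, the oxetane and the C–B bond should be inert under the neutral thermal conditions.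

Step 4
Reactants: 8 methyl 3-(4,4,5,5-tetramethyl-1,3,2-dioxaborolan-2-yl)-4-[3-(triethylsilyloxy)oxetan-3-yl]benzoate
Product: 9 [3-(4,4,5,5-tetramethyl-1,3,2-dioxaborolan-2-yl)-4-[3-(triethylsilyloxy)oxetan-3-yl]phenyl]methanol
Conditions: iBu2AlH, CH2Cl2, −78 → 0 °C; aq. potassium sodium tartrate
Reagents that add atoms: none
Why: Hydride reduction of an aryl ester to the benzylic alcohol with an aluminium hydride, under which the pinacol boronate, the silyl ether and the oxetane should be untouched at low temperature.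

Step 5
Reactants: 9 [3-(4,4,5,5-tetramethyl-1,3,2-dioxaborolan-2-yl)-4-[3-(triethylsilyloxy)oxetan-3-yl]phenyl]methanol, 10 (R)-2-methylbutanoic acid
Product: 11 [3-(4,4,5,5-tetramethyl-1,3,2-dioxaborolan-2-yl)-4-[3-(triethylsilyloxy)oxetan-3-yl]phenyl]methyl (2R)-2-methylbutanoate
Conditions: DIC, DMAP (cat.), CH2Cl2, 0 °C → rt
Reagents that add atoms: none
Why: Steglich esterification of an unhindered benzylic alcohol; the 2R centre is brought in with acid 10 and should not epimerise under carbodiimide activation with catalytic DMAP at low temperature.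

Step 6
Reactants: 11 [3-(4,4,5,5-tetramethyl-1,3,2-dioxaborolan-2-yl)-4-[3-(triethylsilyloxy)oxetan-3-yl]phenyl]methyl (2R)-2-methylbutanoate
Product: 13 [4-[(2R)-2-(hydroxymethyl)oxiran-2-yl]-3-(4,4,5,5-tetramethyl-1,3,2-dioxaborolan-2-yl)phenyl]methyl (2R)-2-methylbutanoate, via bromo bis-silyl ether 12 (not isolated)
Conditions: TMSBr, chiral 2-arylpyrrolidine-derived squaramide hydrogen-bond donor (cat.), t-BuOMe, −78 °C; then TBAF, THF, −78 → 0 °C
Reagents that add atoms: none
Why: Diastereoselective desymmetrising ring opening of a 3,3-disubstituted oxetane with a silyl bromide under anion-binding catalysis, in which squaramide-bound bromide attacks one of the two diastereotopic CH2 groups of the silylated oxetane in an SN2 step and so fixes the quaternary carbinol carbon as 2R under catalyst control without breaking any of its bonds, after which fluoride removes both silyl groups and the tertiary alkoxide displaces bromide (3-exo-tet Williamson closure, favoured over 4-exo return to the oxetane) to give the epoxy alcohol with the centre intact.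

Step 7
Reactants: 13 [4-[(2R)-2-(hydroxymethyl)oxiran-2-yl]-3-(4,4,5,5-tetramethyl-1,3,2-dioxaborolan-2-yl)phenyl]methyl (2R)-2-methylbutanoate, 14 angelic acid
Product: 15 (2R)-2,3-dihydroxy-2-[4-({[(2R)-2-methylbutanoyl]oxy}methyl)-2-(4,4,5,5-tetramethyl-1,3,2-dioxaborolan-2-yl)phenyl]propyl (2Z)-2-methylbut-2-enoate
Conditions: Ti(OiPr)4, CH2Cl2, rt; aq. tartaric acid
Reagents that add atoms: none
Why: Titanium tetraisopropoxide-mediated opening of a 2,3-epoxy alcohol by a carboxylic acid, in which the free primary hydroxyl chelates tetravalent titanium and the bound carboxylate attacks the unsubstituted C3 methylene in an SN2 step, so that the quaternary centre is not touched and stays 2R, while the non-basic conditions at room temperature should preserve the Z alkene and disfavour acyl migration.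

Step 8
Reactants: 15 (2R)-2,3-dihydroxy-2-[4-({[(2R)-2-methylbutanoyl]oxy}methyl)-2-(4,4,5,5-tetramethyl-1,3,2-dioxaborolan-2-yl)phenyl]propyl (2Z)-2-methylbut-2-enoate
Product: 16 (2R)-2,3-dihydroxy-2-[2-hydroxy-4-({[(2R)-2-methylbutanoyl]oxy}methyl)phenyl]propyl (2Z)-2-methylbut-2-enoate
Conditions: 30% H2O2, THF/aq. NaH2PO4–Na2HPO4 (pH 7), 0 °C → rt; aq. Na2S2O3
Reagents that add atoms: hydrogen peroxide, OO
Why: Oxidation of an arylboronic ester to the phenol (peroxide adds to boron, the aryl group migrates from boron to oxygen, the borate is hydrolysed, and any boron chelate with the neighbouring hydroxyls reacts alike), run in neutral buffer so that neither ester is cleaved, the electron-poor angelate alkene is not epoxidised and no base-induced acyl migration between the carbinol oxygens can scramble the quaternary centre.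

Compound list

1 | 3-ethynyloxetan-3-ol | OC1(C#C)COC1 | starting material
2 | triethyl[(3-ethynyloxetan-3-yl)oxy]silane | CC[Si](CC)(CC)OC1(C#C)COC1 | intermediate
3 | {[3-(triethylsilyloxy)oxetan-3-yl]ethynyl}lithium | [Li]C#CC1(O[Si](CC)(CC)CC)COC1 | intermediate (not isolated)
4 | lithium isopropoxy(pinacolato){[3-(triethylsilyloxy)oxetan-3-yl]ethynyl}borate | [Li+].CC(C)O[B-]1(C#CC2(O[Si](CC)(CC)CC)COC2)OC(C)(C)C(C)(C)O1 | intermediate (not isolated)
5 | 2-{[3-(triethylsilyloxy)oxetan-3-yl]ethynyl}-4,4,5,5-tetramethyl-1,3,2-dioxaborolane | CC[Si](CC)(CC)OC1(C#CB2OC(C)(C)C(C)(C)O2)COC1 | intermediate (key-step precursor)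
6 | methyl coumalate (methyl 2-oxo-2H-pyran-5-carboxylate) | COC(=O)C1=COC(=O)C=C1 | starting material
7 | methyl 3-oxo-7-(4,4,5,5-tetramethyl-1,3,2-dioxaborolan-2-yl)-8-[3-(triethylsilyloxy)oxetan-3-yl]-2-oxabicyclo[2.2.2]octa-5,7-diene-6-carboxylate (racemic) | O=C1OC2C(C(=O)OC)=CC1C(C3(O[Si](CC)(CC)CC)COC3)=C2B4OC(C)(C)C(C)(C)O4 | intermediate (not isolated)
8 | methyl 3-(4,4,5,5-tetramethyl-1,3,2-dioxaborolan-2-yl)-4-[3-(triethylsilyloxy)oxetan-3-yl]benzoate | COC(=O)c1ccc(C2(O[Si](CC)(CC)CC)COC2)c(B2OC(C)(C)C(C)(C)O2)c1 | intermediate (key-step product)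
9 | [3-(4,4,5,5-tetramethyl-1,3,2-dioxaborolan-2-yl)-4-[3-(triethylsilyloxy)oxetan-3-yl]phenyl]methanol | OCc1ccc(C2(O[Si](CC)(CC)CC)COC2)c(B2OC(C)(C)C(C)(C)O2)c1 | intermediate
10 | (R)-2-methylbutanoic acid | OC(=O)[C@H](C)CC | starting material
11 | [3-(4,4,5,5-tetramethyl-1,3,2-dioxaborolan-2-yl)-4-[3-(triethylsilyloxy)oxetan-3-yl]phenyl]methyl (2R)-2-methylbutanoate | O=C(OCc1ccc(C2(O[Si](CC)(CC)CC)COC2)c(B2OC(C)(C)C(C)(C)O2)c1)[C@H](C)CC | intermediate
12 | [4-[(2R)-1-bromo-2-(triethylsilyloxy)-3-(trimethylsilyloxy)propan-2-yl]-3-(4,4,5,5-tetramethyl-1,3,2-dioxaborolan-2-yl)phenyl]methyl (2R)-2-methylbutanoate | BrC[C@](O[Si](CC)(CC)CC)(CO[Si](C)(C)C)c1ccc(COC(=O)[C@H](C)CC)cc1B1OC(C)(C)C(C)(C)O1 | intermediate (not isolated)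
13 | [4-[(2R)-2-(hydroxymethyl)oxiran-2-yl]-3-(4,4,5,5-tetramethyl-1,3,2-dioxaborolan-2-yl)phenyl]methyl (2R)-2-methylbutanoate | C1[C@](O1)(CO)c2ccc(COC(=O)[C@H](C)CC)cc2B3OC(C)(C)C(C)(C)O3 | intermediate
14 | angelic acid ((2Z)-2-methylbut-2-enoic acid) | C/C=C(/C)C(=O)O | starting material
15 | (2R)-2,3-dihydroxy-2-[4-({[(2R)-2-methylbutanoyl]oxy}methyl)-2-(4,4,5,5-tetramethyl-1,3,2-dioxaborolan-2-yl)phenyl]propyl (2Z)-2-methylbut-2-enoate | C/C=C(/C)C(=O)OC[C@](O)(CO)c1ccc(COC(=O)[C@H](C)CC)cc1B1OC(C)(C)C(C)(C)O1 | intermediate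
16 | (2R)-2,3-dihydroxy-2-[2-hydroxy-4-({[(2R)-2-methylbutanoyl]oxy}methyl)phenyl]propyl (2Z)-2-methylbut-2-enoate | C/C=C(/C)C(=O)OC[C@](O)(CO)c1ccc(COC(=O)[C@H](C)CC)cc1O | target

Total step count: 8. Longest linear sequence: 8 steps (1 to 16).

Steps most likely to fail

Step 3. The unsymmetrical alkyne may add in the opposite orientation or without preference, or the coumalate may be consumed by self-condensation before the hindered alkyne reacts. The fallback replaces ring synthesis by a classical aryl–carbonyl construction. It sets out from none of the numbered compounds (it replaces 1 to 7 and starts from purchased methyl 3-bromo-4-iodobenzoate and oxetan-3-one) and comes back to the route at compound 8. Iodine–magnesium exchange (iPrMgCl·LiCl, THF, −40 °C) should give methyl 3-bromo-4-(chloromagnesio)benzoate F1. This adds to oxetan-3-one to give methyl 3-bromo-4-(3-hydroxyoxetan-3-yl)benzoate F2. Silylation (Et3SiOTf, 2,6-lutidine) gives methyl 3-bromo-4-[3-(triethylsilyloxy)oxetan-3-yl]benzoate F3. Miyaura borylation (B2pin2, Pd2(dba)3, XPhos, KOAc, dioxane, 90 °C; zerovalent palladium) should then give 8.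

Step 6. Bromide may be delivered to the two diastereotopic methylene groups with little discrimination, because the oxetane is flanked by a silyloxy group and an ortho-borylated arene; the bromo alkoxide may also close back to the oxetane when fluoride is added. The fallback desymmetrises an acyclic triol by acylation instead of the oxetane by ring opening. It sets out from compound 11 and comes back at compound 15. Uncatalysed opening of 11 with TMSBr (CH2Cl2, 0 °C) gives the bromo bis-silyl ether as both configurations at the new centre F4. TBAF converts it into the epoxy alcohol as both configurations F5. Dilute HClO4 in aqueous THF hydrolyses the epoxide to [4-(1,2,3-trihydroxypropan-2-yl)-3-(4,4,5,5-tetramethyl-1,3,2-dioxaborolan-2-yl)phenyl]methyl (2R)-2-methylbutanoate F6, in which the carbinol carbon is no longer stereogenic. Copper-catalysed desymmetrising monoacylation of this 2-aryl glycerol (CuCl2, chiral bis(oxazoline) ligand, Et3N, THF) uses (2Z)-2-methylbut-2-enoyl chloride F7, made from 14 with 1-chloro-N,N,2-trimethylprop-1-en-1-amine under neutral conditions. It should distinguish the two primary hydroxyls and give 15 directly.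

Step 7. The carboxylate may attack the benzylic epoxide carbon through an ionising pathway, or the titanium alkoxide may promote acyl migration among the three oxygens; either would erode constitution or configuration. The fallback uses a basic SN2 opening of a protected epoxide instead of Lewis-acid chelation. It sets out from compound 13 and comes back at compound 16. Silylation (TBSCl, imidazole) gives [4-[(2S)-2-({[tert-butyl(dimethyl)silyl]oxy}methyl)oxiran-2-yl]-3-(4,4,5,5-tetramethyl-1,3,2-dioxaborolan-2-yl)phenyl]methyl (2R)-2-methylbutanoate F8; the descriptor changes by the sequence rule only. Cesium angelate (14, Cs2CO3 cat., DMF, 50 °C) opens the epoxide at its methylene carbon to give (2S)-3-{[tert-butyl(dimethyl)silyl]oxy}-2-hydroxy-2-[4-({[(2R)-2-methylbutanoyl]oxy}methyl)-2-(4,4,5,5-tetramethyl-1,3,2-dioxaborolan-2-yl)phenyl]propyl (2Z)-2-methylbut-2-enoate F9, whose masked primary oxygen cannot accept the acyl group. Neutral H2O2 oxidation as in step 8 gives (2S)-3-{[tert-butyl(dimethyl)silyl]oxy}-2-hydroxy-2-[2-hydroxy-4-({[(2R)-2-methylbutanoyl]oxy}methyl)phenyl]propyl (2Z)-2-methylbut-2-enoate F10. HF·pyridine in THF then gives 16.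

Further compounds

F1 | step 3 | methyl 3-bromo-4-(chloromagnesio)benzoate (LiCl complex) | COC(=O)c1ccc([Mg]Cl)c(Br)c1
F2 | step 3 | methyl 3-bromo-4-(3-hydroxyoxetan-3-yl)benzoate | COC(=O)c1ccc(C2(O)COC2)c(Br)c1
F3 | step 3 | methyl 3-bromo-4-[3-(triethylsilyloxy)oxetan-3-yl]benzoate | COC(=O)c1ccc(C2(O[Si](CC)(CC)CC)COC2)c(Br)c1
F4 | step 6 | [4-[1-bromo-2-(triethylsilyloxy)-3-(trimethylsilyloxy)propan-2-yl]-3-(4,4,5,5-tetramethyl-1,3,2-dioxaborolan-2-yl)phenyl]methyl (2R)-2-methylbutanoate, both configurations at C2 of the propane | BrCC(O[Si](CC)(CC)CC)(CO[Si](C)(C)C)c1ccc(COC(=O)[C@H](C)CC)cc1B1OC(C)(C)C(C)(C)O1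
F5 | step 6 | [4-[2-(hydroxymethyl)oxiran-2-yl]-3-(4,4,5,5-tetramethyl-1,3,2-dioxaborolan-2-yl)phenyl]methyl (2R)-2-methylbutanoate, both configurations at the oxirane carbon | OCC1(CO1)c1ccc(COC(=O)[C@H](C)CC)cc1B1OC(C)(C)C(C)(C)O1
F6 | step 6 | [4-(1,2,3-trihydroxypropan-2-yl)-3-(4,4,5,5-tetramethyl-1,3,2-dioxaborolan-2-yl)phenyl]methyl (2R)-2-methylbutanoate | OCC(O)(CO)c1ccc(COC(=O)[C@H](C)CC)cc1B1OC(C)(C)C(C)(C)O1
F7 | step 6 | (2Z)-2-methylbut-2-enoyl chloride | C/C=C(/C)C(Cl)=O
F8 | step 7 | [4-[(2S)-2-({[tert-butyl(dimethyl)silyl]oxy}methyl)oxiran-2-yl]-3-(4,4,5,5-tetramethyl-1,3,2-dioxaborolan-2-yl)phenyl]methyl (2R)-2-methylbutanoate | C1[C@](O1)(CO[Si](C)(C)C(C)(C)C)c2ccc(COC(=O)[C@H](C)CC)cc2B3OC(C)(C)C(C)(C)O3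
F9 | step 7 | (2S)-3-{[tert-butyl(dimethyl)silyl]oxy}-2-hydroxy-2-[4-({[(2R)-2-methylbutanoyl]oxy}methyl)-2-(4,4,5,5-tetramethyl-1,3,2-dioxaborolan-2-yl)phenyl]propyl (2Z)-2-methylbut-2-enoate | C/C=C(/C)C(=O)OC[C@](O)(CO[Si](C)(C)C(C)(C)C)c1ccc(COC(=O)[C@H](C)CC)cc1B1OC(C)(C)C(C)(C)O1
F10 | step 7 | (2S)-3-{[tert-butyl(dimethyl)silyl]oxy}-2-hydroxy-2-[2-hydroxy-4-({[(2R)-2-methylbutanoyl]oxy}methyl)phenyl]propyl (2Z)-2-methylbut-2-enoate | C/C=C(/C)C(=O)OC[C@](O)(CO[Si](C)(C)C(C)(C)C)c1ccc(COC(=O)[C@H](C)CC)cc1O
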